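## Analysis of the target

- **Skeleton.** The target is isofraxidin (7-hydroxy-6,8-dimethoxycoumarin) etherified at O7 with a C15 rearranged-drimane unit. Numbering used throughout: ring A = C1–C2–C3(=O)–C4–C5–C10; ring B = C5–C6–C7–C8–C9–C10; C11 = the OCH2 carbon on C9. In systematic names C9, C8, C5, C4, C3 and C10 become naphthalene C1, C2, C4a, C5, C6 and C8a. The target is then 7-{[(1R,2R,4aS,5R,8aR)-1,2,4a,5-tetramethyl-6-oxodecahydronaphthalen-1-yl]methoxy}-6,8-dimethoxy-2H-chromen-2-one.
- **Stereocentres.** C4, C5, C8, C9 and C10 are contiguous on a trans-decalin. The methyl groups on C4, C5 and C9 lie on one face; H-10, the C8 methyl group and C11 lie on the other.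
- **Conformation.** In the chair–chair form the C5 and C9 methyl groups are syn-diaxial, C11 is equatorial, the C8 methyl group is axial (anti to the C9 methyl group) and the C4 methyl group is equatorial.
- **What can and cannot be corrected.** C4 is α to the ketone and sits in its thermodynamic (equatorial) arrangement, so it is self-correcting. C5 and C9 are quaternary, and C8 and C10 cannot be epimerised.
- **The C8 problem.** The axial C8 methyl group, cis to C11, is the epimer that a hydrogenation of a C8 alkene would not give, because hydrogen would arrive anti to the two axial methyl groups. A biogenetic C9→C8 hydride shift would not give it either. The C8–C9 relationship therefore has to come from a stereospecific C–C bond formation.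
- **Ring B has no functional group**, so any retron there has to be introduced; a C6=C7 double bond is the natural one.
- **Sensitive groups.** The coumarin lactone and its C3=C4 bond are sensitive to base, nucleophiles and hydrogenation. The ketone is enolisable. The ether sits on a neopentyl carbon, so O–C11 bond formation is slow.

## Retrosynthetic reasoning

**Ketone last.** The C3 ketone of 19 is taken back to the equatorial silyl ether in 17 via alcohol 18. A protected carbinol at C3 keeps C4 configurationally fixed through the whole route. In the key step it also serves, together with the C4 methyl group, as a second equatorial anchor that is erased only at the end.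

**Ether bond O–C11.** 17 is cut into the neopentyl alcohol 15 and coumarin 16. The cut is made here because 16 is a commercial, acidic phenol. It is made late because the coumarin C3=C4 bond would not survive the ring-B hydrogenation. The forward step is a Mitsunobu-type dehydrative alkylation at a neopentyl carbon, which is the second risk of the route.

**Redox adjustment.** 15 comes from 13 by reduction of the formyl group (14) and saturation of C6=C7. This reintroduces the Diels–Alder retron in ring B: a cyclohexene with a formyl group on C9.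

**Key disconnection.** In 13 the bonds C5–C10 and C8–C9 are cut together, which opens both rings and gives the acyclic (E,E,E)-trienal 12.
- The bonds are cut here because they are the only pair whose cleavage leaves a tether (C1–C4) with a terminally activated (E)-2-methyl-enal on one side and a diene on the other.
- The gain: four of the five stereocentres (C5, C8, C9, C10), including both quaternary carbons, arise in one step from alkene geometry and from the (C3, C4) stereodiad. The C8–C9 relationship follows from the endo rule and is not left to a reduction.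
- The forward reaction must achieve an endo, trans-fused intramolecular Diels–Alder reaction on the diene face dictated by the tether.

**Trienal assembly.** 12 is cut at C6–C7 into vinyl iodide 10 and boronate 11 (Suzuki–Miyaura coupling, retention of both geometries). 10 is cut at C9=C10 into the terminal alkene 8 and methacrolein 9 (cross-metathesis, E-selective). 8 comes from alkyne 6 by syn-carboalumination and iodinolysis, which fixes the "inside" C5 methyl group and the E geometry.

**Stereodiad.** 6 is the silyl ether of 5, which is cut at C3–C4 into pent-4-enal 4 and the chiral allenylstannane 3. Compound 3 comes from 2 and from the bought stereocentre of 1. This is the only stereochemistry introduced from outside; all other centres are relayed from it.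

## Alternatives that were turned down

**Alternative 1:** the textbook route.
- Disconnection: ring A/B from a proline-catalysed Robinson annulation giving the Wieland–Miescher ketone A1, whose angular methyl group becomes the C5 methyl group.
- Forward: deconjugative double alkylation of the enone at C9, reduction of the ring-fusion alkene, methylenation and hydrogenation at C8, then a 1,2-carbonyl transposition with methylation (C4 ketone to C4 methyl/C3 ketone), then etherification.
- Turned down: hydrogenation at C8 would deliver hydrogen anti to the axial C5 and C9 methyl groups. That makes the C8 methyl group equatorial and cis to the C9 methyl group, which is the C8 epimer of the target. The order and facial sense of the two C9 alkylations are also governed by the same axial methyl group. Most of the roughly sixteen or more steps would be functional-group traffic.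

**Alternative 2:** the biomimetic route.
- Disconnection: the whole decalin from the (S)-epoxyfarnesyl ether A2 of 16.
- Forward: Lewis-acid epoxy-polyene cyclisation to the drimanyl C8 cation, then a backbone rearrangement (H9→C8, Me10→C9, H5→C10, Me4→C5, H3→C4) ending in the C3 ketone.
- Turned down: the suprafacial hydride shift from C9 to C8 necessarily leaves the C8 and C9 methyl groups cis, again the C8 epimer. Four consecutive 1,2-shifts would each compete with elimination at a tertiary cation. The allylic aryl ether of A2 would ionise under the acid needed.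

**Alternative 3:** ring A by intermolecular Diels–Alder reaction.
- Disconnection: ring A from the ring-B enone A3 (C6 ketone, C5=C10) and the 3-silyloxy-1,3-pentadiene A4, which would give the C3 ketone and C4 methyl group directly.
- Turned down: addition to a cyclic dienophile can only give a cis ring fusion, and C10 could not be epimerised because the activating carbonyl is at C6, not C1. The 2-silyloxy group of A4 directs its substituted terminus to C10, the wrong regiochemistry. The C6 carbonyl would have to be removed. A3 itself would need an asymmetric synthesis of C8 and C9, which is the hard part of the problem.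

Key step: step 8

Assumption: compounds 1, 4, 9, 11 and 16 are taken as commercially available; the anti SN2′/anti SE2′ course of the allenylstannane chemistry is assumed to hold for this unbranched aldehyde as for its known analogues.

## Route

Step 1
Reactants: 1 but-3-yn-2-ol
Product: 2 but-3-yn-2-yl methanesulfonate
Conditions: MsCl, Et3N, CH2Cl2, −78 to 0 °C
Reagents that add atoms: methanesulfonyl chloride, CS(=O)(=O)Cl
Why: Sulfonylation of a secondary alcohol; the stereocentre is not touched.

Step 2
Reactants: 2 but-3-yn-2-yl methanesulfonate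
Product: 3 tributyl(buta-1,2-dien-1-yl)stannane
Conditions: Bu3SnH, LDA, THF, 0 °C; CuBr·SMe2, −78 °C; then 2, −78 °C
Reagents that add atoms: tributyltin hydride, CCCC[SnH](CCCC)CCCC
Why: Anti-SN2′ displacement of the propargylic mesylate by a stannylcopper reagent; the centre chirality of 2 is converted into the axial chirality of the allene.

Step 3
Reactants: 3 tributyl(buta-1,2-dien-1-yl)stannane of the enantiomeric series that gives the (3R,4R) alcohol; 4 pent-4-enal
Product: 5 (3R,4R)-3-methyloct-7-en-1-yn-4-ol
Conditions: BF3·OEt2, CH2Cl2, −78 °C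
Reagents that add atoms: none
Why: Lewis-acid-promoted SE2′ addition of a chiral allenylstannane to an aldehyde (Marshall propargylation); anti-SE2′ attack sets the methyl-bearing carbon (future C4) from the allene axis, and the open transition state should give the syn carbinol (future C3).

Step 4
Reactants: 5 (3R,4R)-3-methyloct-7-en-1-yn-4-ol
Product: 6 tert-butyl(dimethyl){[(3R,4R)-3-methyloct-7-en-1-yn-4-yl]oxy}silane
Conditions: TBSOTf, 2,6-lutidine, CH2Cl2, 0 °C
Reagents that add atoms: tert-butyldimethylsilyl trifluoromethanesulfonate, CC(C)(C)[Si](C)(C)OS(=O)(=O)C(F)(F)F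
Why: Silylation of a secondary alcohol; the bulky ether later serves as an equatorial anchor and blocks oxa-Michael addition to the enal.

Step 5
Reactants: 6 tert-butyl(dimethyl){[(3R,4R)-3-methyloct-7-en-1-yn-4-yl]oxy}silane
Product: 8 tert-butyl{[(1E,3R,4R)-1-iodo-2,3-dimethylocta-1,7-dien-4-yl]oxy}dimethylsilane, via alkenyl(dimethyl)alane 7 (not isolated)
Conditions: Me3Al, Cp2ZrCl2, CH2Cl2, 0 °C to rt; then I2, THF, −30 to 0 °C
Reagents that add atoms: trimethylaluminium, C[Al](C)C; iodine, II
Why: Zirconium-catalysed syn-methylalumination of the terminal alkyne (Negishi carboalumination) and iodinolysis with retention give the (E)-2-methyl-1-iodoalkene; the isolated terminal alkene should react much more slowly than the alkyne.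

Step 6
Reactants: 8 tert-butyl{[(1E,3R,4R)-1-iodo-2,3-dimethylocta-1,7-dien-4-yl]oxy}dimethylsilane; 9 methacrolein
Product: 10 (2E,6R,7R,8E)-6-{[tert-butyl(dimethyl)silyl]oxy}-9-iodo-2,7,8-trimethylnona-2,8-dienal
Conditions: second-generation Hoveyda–Grubbs catalyst (5 mol%), excess 9, CH2Cl2, 40 °C
Reagents that add atoms: none
Why: Olefin cross-metathesis of a terminal alkene with methacrolein should give the (E)-2-methyl-enal; the trisubstituted iodoalkene is sterically and electronically poor for the ruthenium carbene.

Step 7
Reactants: 10 (2E,6R,7R,8E)-6-{[tert-butyl(dimethyl)silyl]oxy}-9-iodo-2,7,8-trimethylnona-2,8-dienal; 11 4,4,5,5-tetramethyl-2-[(1E)-prop-1-en-1-yl]-1,3,2-dioxaborolane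
Product: 12 (2E,6R,7R,8E,10E)-6-{[tert-butyl(dimethyl)silyl]oxy}-2,7,8-trimethyldodeca-2,8,10-trienal
Conditions: Pd(dppf)Cl2 (5 mol%), aq. K3PO4, THF, rt
Reagents that add atoms: none
Why: Suzuki–Miyaura coupling of an alkenyl iodide with an alkenylboronate proceeds with retention at both partners and gives the (8E,10E)-diene; the mild base tolerates the enal.

Step 8
Reactants: 12 (2E,6R,7R,8E,10E)-6-{[tert-butyl(dimethyl)silyl]oxy}-2,7,8-trimethyldodeca-2,8,10-trienal
Product: 13 (1R,2R,4aS,5R,6R,8aR)-6-{[tert-butyl(dimethyl)silyl]oxy}-1,2,4a,5-tetramethyl-1,2,4a,5,6,7,8,8a-octahydronaphthalene-1-carbaldehyde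
Conditions: Me2AlCl (1.2 equiv), CH2Cl2, −78 to −20 °C
Reagents that add atoms: none
Why: Coordination of Me2AlCl to the formyl oxygen lowers the LUMO of the (E)-2-methyl-enal, which adds across the C5=C6–C7=C8 diene in a concerted, asynchronous [4+2] cycloaddition (Lewis-acid-promoted intramolecular Diels–Alder reaction of a 1,7,9-decatriene-type trienal, a known way to trans-decalin carbaldehydes). Ring B closes as the new cyclohexene through the σ-bonds C5–C10 and C8–C9, and ring A closes at the same time through C5–C10 with the four-carbon tether C1–C4 in a chair. Suprafacial addition turns the (E)-enal geometry into the C9/C10 relationship (H-10 cis to the formyl group) and the (8E,10E)-diene geometry into the C5/C8 relationship (C5 methyl "inside", C8 methyl "outside", hence trans across ring B). The endo position of the aluminium-bound formyl group ties the two pairs together: it puts the C8 methyl group cis to the formyl carbon and forces the trans ring fusion, so C5, C8, C9 and C10 should emerge in the relative configuration of the target. The absolute sense is relayed from the (6R,7R) stereodiad: only one diene face lets both the silyloxy group (C3) and the methyl group (C4) sit equatorial on the chair tether, while the other face would make both axial with the silyloxy group syn-pentane to the C5 methyl group. The step needs endo over exo selectivity and this facial selectivity; the first rests on Lewis-acid complexation of a terminally activated formyl dienophile, the second on the syn stereodiad. The inside methyl group at C5 disfavours the s-cis diene and slows the reaction, which is why the most reactive activation (enal plus aluminium Lewis acid) is chosen.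

Step 9
Reactants: 13 (1R,2R,4aS,5R,6R,8aR)-6-{[tert-butyl(dimethyl)silyl]oxy}-1,2,4a,5-tetramethyl-1,2,4a,5,6,7,8,8a-octahydronaphthalene-1-carbaldehyde
Product: 14 [(1R,2R,4aS,5R,6R,8aR)-6-{[tert-butyl(dimethyl)silyl]oxy}-1,2,4a,5-tetramethyl-1,2,4a,5,6,7,8,8a-octahydronaphthalen-1-yl]methanol
Conditions: NaBH4, MeOH/THF, 0 °C
Reagents that add atoms: none
Why: Hydride reduction of a non-enolisable aldehyde; no stereocentre is formed or put at risk.

Step 10
Reactants: 14 [(1R,2R,4aS,5R,6R,8aR)-6-{[tert-butyl(dimethyl)silyl]oxy}-1,2,4a,5-tetramethyl-1,2,4a,5,6,7,8,8a-octahydronaphthalen-1-yl]methanol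
Product: 15 [(1R,2R,4aS,5R,6R,8aR)-6-{[tert-butyl(dimethyl)silyl]oxy}-1,2,4a,5-tetramethyldecahydronaphthalen-1-yl]methanol
Conditions: H2 (1 atm), PtO2, EtOAc, rt
Reagents that add atoms: none
Why: Heterogeneous hydrogenation of the cis-disubstituted C6=C7 bond creates no stereocentre; platinum is chosen over palladium to suppress double-bond migration towards C8, and the step precedes the introduction of the coumarin.

Step 11
Reactants: 15 [(1R,2R,4aS,5R,6R,8aR)-6-{[tert-butyl(dimethyl)silyl]oxy}-1,2,4a,5-tetramethyldecahydronaphthalen-1-yl]methanol; 16 isofraxidin (7-hydroxy-6,8-dimethoxy-2H-chromen-2-one)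
Product: 17 7-{[(1R,2R,4aS,5R,6R,8aR)-6-{[tert-butyl(dimethyl)silyl]oxy}-1,2,4a,5-tetramethyldecahydronaphthalen-1-yl]methoxy}-6,8-dimethoxy-2H-chromen-2-one
Conditions: cyanomethylenetributylphosphorane (CMBP), toluene, 110 °C, sealed tube
Reagents that add atoms: none
Why: Mitsunobu-type dehydrative O-alkylation of an acidic phenol; the thermally robust phosphorane allows the temperature that SN2 displacement of the alkoxyphosphonium group at a neopentyl carbon needs, and C11 carries no β-hydrogen, so elimination cannot compete.

Step 12
Reactants: 17 7-{[(1R,2R,4aS,5R,6R,8aR)-6-{[tert-butyl(dimethyl)silyl]oxy}-1,2,4a,5-tetramethyldecahydronaphthalen-1-yl]methoxy}-6,8-dimethoxy-2H-chromen-2-one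
Product: 18 7-{[(1R,2R,4aS,5R,6R,8aR)-6-hydroxy-1,2,4a,5-tetramethyldecahydronaphthalen-1-yl]methoxy}-6,8-dimethoxy-2H-chromen-2-one
Conditions: HF·pyridine, THF, 0 °C to rt
Reagents that add atoms: none
Why: Acidic fluoride cleaves the secondary silyl ether and leaves the coumarin lactone and the aryl ether untouched.

Step 13
Reactants: 18 7-{[(1R,2R,4aS,5R,6R,8aR)-6-hydroxy-1,2,4a,5-tetramethyldecahydronaphthalen-1-yl]methoxy}-6,8-dimethoxy-2H-chromen-2-one
Product: 19 7-{[(1R,2R,4aS,5R,8aR)-1,2,4a,5-tetramethyl-6-oxodecahydronaphthalen-1-yl]methoxy}-6,8-dimethoxy-2H-chromen-2-one (target)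
Conditions: Dess–Martin periodinane, NaHCO3, CH2Cl2, rt
Reagents that add atoms: none
Why: Buffered Dess–Martin oxidation of the secondary alcohol; the adjacent C4 methyl group is already equatorial (thermodynamic), so enolisation cannot erode it.

## Compound list

1 | but-3-yn-2-ol (one enantiomer; the SMILES omit the configuration of 1–3) | CC(C#C)O | starting material
2 | but-3-yn-2-yl methanesulfonate | CC(C#C)OS(C)(=O)=O | intermediate
3 | tributyl(buta-1,2-dien-1-yl)stannane | CCCC[Sn](CCCC)(CCCC)C([H])=C=C([H])C | intermediate
4 | pent-4-enal | C=CCCC=O | starting material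
5 | (3R,4R)-3-methyloct-7-en-1-yn-4-ol | C#C[C@@H](C)[C@H](O)CCC=C | intermediate
6 | tert-butyl(dimethyl){[(3R,4R)-3-methyloct-7-en-1-yn-4-yl]oxy}silane | C#C[C@@H](C)[C@H](O[Si](C)(C)C(C)(C)C)CCC=C | intermediate
7 | [(1E,3R,4R)-4-{[tert-butyl(dimethyl)silyl]oxy}-2,3-dimethylocta-1,7-dien-1-yl]dimethylalane | C[Al](C)/C=C(\C)[C@@H](C)[C@H](O[Si](C)(C)C(C)(C)C)CCC=C | intermediate
8 | tert-butyl{[(1E,3R,4R)-1-iodo-2,3-dimethylocta-1,7-dien-4-yl]oxy}dimethylsilane | I/C=C(\C)[C@@H](C)[C@H](O[Si](C)(C)C(C)(C)C)CCC=C | intermediate
9 | methacrolein (2-methylprop-2-enal) | CC(=C)C=O | starting material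
10 | (2E,6R,7R,8E)-6-{[tert-butyl(dimethyl)silyl]oxy}-9-iodo-2,7,8-trimethylnona-2,8-dienal | O=C/C(C)=C/CC[C@@H](O[Si](C)(C)C(C)(C)C)[C@H](C)/C(C)=C/I | intermediate
11 | 4,4,5,5-tetramethyl-2-[(1E)-prop-1-en-1-yl]-1,3,2-dioxaborolane | C/C=C/B1OC(C)(C)C(C)(C)O1 | starting material
12 | (2E,6R,7R,8E,10E)-6-{[tert-butyl(dimethyl)silyl]oxy}-2,7,8-trimethyldodeca-2,8,10-trienal | O=C/C(C)=C/CC[C@@H](O[Si](C)(C)C(C)(C)C)[C@H](C)/C(C)=C/C=C/C | intermediate
13 | (1R,2R,4aS,5R,6R,8aR)-6-{[tert-butyl(dimethyl)silyl]oxy}-1,2,4a,5-tetramethyl-1,2,4a,5,6,7,8,8a-octahydronaphthalene-1-carbaldehyde | O=C[C@@]1(C)[C@@H]2CC[C@@H](O[Si](C)(C)C(C)(C)C)[C@H](C)[C@@]2(C)C=C[C@H]1C | intermediate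
14 | [(1R,2R,4aS,5R,6R,8aR)-6-{[tert-butyl(dimethyl)silyl]oxy}-1,2,4a,5-tetramethyl-1,2,4a,5,6,7,8,8a-octahydronaphthalen-1-yl]methanol | OC[C@@]1(C)[C@@H]2CC[C@@H](O[Si](C)(C)C(C)(C)C)[C@H](C)[C@@]2(C)C=C[C@H]1C | intermediate
15 | [(1R,2R,4aS,5R,6R,8aR)-6-{[tert-butyl(dimethyl)silyl]oxy}-1,2,4a,5-tetramethyldecahydronaphthalen-1-yl]methanol | OC[C@@]1(C)[C@@H]2CC[C@@H](O[Si](C)(C)C(C)(C)C)[C@H](C)[C@@]2(C)CC[C@H]1C | intermediate
16 | isofraxidin (7-hydroxy-6,8-dimethoxy-2H-chromen-2-one) | COc1cc2ccc(=O)oc2c(OC)c1O | starting material
17 | 7-{[(1R,2R,4aS,5R,6R,8aR)-6-{[tert-butyl(dimethyl)silyl]oxy}-1,2,4a,5-tetramethyldecahydronaphthalen-1-yl]methoxy}-6,8-dimethoxy-2H-chromen-2-one | COc1cc2ccc(=O)oc2c(OC)c1OC[C@@]1(C)[C@@H]2CC[C@@H](O[Si](C)(C)C(C)(C)C)[C@H](C)[C@@]2(C)CC[C@H]1C | intermediate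
18 | 7-{[(1R,2R,4aS,5R,6R,8aR)-6-hydroxy-1,2,4a,5-tetramethyldecahydronaphthalen-1-yl]methoxy}-6,8-dimethoxy-2H-chromen-2-one | COc1cc2ccc(=O)oc2c(OC)c1OC[C@@]1(C)[C@@H]2CC[C@@H](O)[C@H](C)[C@@]2(C)CC[C@H]1C | intermediate
19 | 7-{[(1R,2R,4aS,5R,8aR)-1,2,4a,5-tetramethyl-6-oxodecahydronaphthalen-1-yl]methoxy}-6,8-dimethoxy-2H-chromen-2-one | COc1cc2ccc(=O)oc2c(OC)c1OC[C@@]1(C)[C@@H]2CCC(=O)[C@H](C)[C@@]2(C)CC[C@H]1C | target

## Step count and risk

Total step count: 13. Longest linear sequence: 13 steps (steps 1–13 from 1; 11 steps from 4).

**Step 8 (key step).**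
- What may go wrong: the inside methyl group at C5 may make the cycloaddition slow enough for Lewis-acid-induced ionisation or isomerisation of the diene to compete. Endo selectivity may erode, because the endo mode has to build the developing syn-diaxial C5/C9 methyl interaction; this would give cis-fused material.
- Fallback: the dienophile is changed from a neutral enal to a cationic one. From 12, acetalisation with 1,2-bis(trimethylsilyloxy)ethane and catalytic TMSOTf in CH2Cl2 at −78 °C would give the alkenyl dioxolane F1. The same TMSOTf would ionise it to an alkoxyallyl cation, a far stronger dienophile that reacts at low temperature (ionic Diels–Alder reaction), and close it to the decalin dioxolane F2. Mild acidic hydrolysis (PPTS, wet acetone) would then return to the route at 13.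

**Step 11.**
- What may go wrong: slow SN2 displacement at the neopentyl C11, flanked by the quaternary C9 and the axial C8 methyl group, so that the activated alcohol decomposes or is returned unchanged.
- Fallback: the bond is formed on the aryl side instead. Compound 16 would be converted with Tf2O/pyridine into the aryl triflate F3. Palladium-catalysed C–O cross-coupling of F3 with 15 (Pd2(dba)3, tBuBrettPhos, Cs2CO3, toluene, 90 °C) uses the hindered alcohol as nucleophile, a role in which neopentyl-type alcohols are good partners, and rejoins the route at 17.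

**Step 3.**
- What may go wrong: incomplete syn selectivity with an unbranched aldehyde, leaving anti isomer that would spoil the diequatorial control in step 8.
- Fallback: from 4, a boron-mediated Evans syn aldol reaction with (S)-4-benzyl-3-propanoyloxazolidin-2-one (Bu2BOTf, iPr2NEt) would give the syn-aldol adduct F4. Transamidation (MeONHMe·HCl, Me3Al) to the Weinreb amide F5, silylation to the silyl ether F6, DIBAL-H reduction to the aldehyde F7 and Ohira–Bestmann alkynylation (K2CO3, MeOH) would rejoin the route at 6.

**Step 6.**
- What may go wrong: engagement of the iodoalkene by the ruthenium carbene (ring closure to a cyclohexene or catalyst death), or incomplete E selectivity.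
- Fallback: from 8, chemoselective oxidative cleavage of the terminal alkene (OsO4 cat., NaIO4, 2,6-lutidine, dioxane/H2O) would give the aldehyde F8. A Wittig reaction of F8 with 2-(triphenylphosphoranylidene)propanal in toluene at 80 °C would give the (E)-enal and rejoin the route at 10.

## Further compounds

F1 | step 8 | 2-[(2E,6R,7R,8E,10E)-6-{[tert-butyl(dimethyl)silyl]oxy}-7,8-dimethyldodeca-2,8,10-trien-2-yl]-1,3-dioxolane | O1CCOC1/C(C)=C/CC[C@@H](O[Si](C)(C)C(C)(C)C)[C@H](C)/C(C)=C/C=C/C
F2 | step 8 | 2-[(1R,2R,4aS,5R,6R,8aR)-6-{[tert-butyl(dimethyl)silyl]oxy}-1,2,4a,5-tetramethyl-1,2,4a,5,6,7,8,8a-octahydronaphthalen-1-yl]-1,3-dioxolane | O1CCOC1[C@@]2(C)[C@@H]3CC[C@@H](O[Si](C)(C)C(C)(C)C)[C@H](C)[C@@]3(C)C=C[C@H]2C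
F3 | step 11 | 6,8-dimethoxy-2-oxo-2H-chromen-7-yl trifluoromethanesulfonate | COc1cc2ccc(=O)oc2c(OC)c1OS(=O)(=O)C(F)(F)F
F4 | step 3 | (4S)-4-benzyl-3-[(2S,3R)-3-hydroxy-2-methylhept-6-enoyl]-1,3-oxazolidin-2-one | C=CCC[C@@H](O)[C@H](C)C(=O)N1[C@@H](Cc2ccccc2)COC1=O
F5 | step 3 | (2S,3R)-3-hydroxy-N-methoxy-N,2-dimethylhept-6-enamide | C=CCC[C@@H](O)[C@H](C)C(=O)N(C)OC
F6 | step 3 | (2S,3R)-3-{[tert-butyl(dimethyl)silyl]oxy}-N-methoxy-N,2-dimethylhept-6-enamide | C=CCC[C@@H](O[Si](C)(C)C(C)(C)C)[C@H](C)C(=O)N(C)OC
F7 | step 3 | (2S,3R)-3-{[tert-butyl(dimethyl)silyl]oxy}-2-methylhept-6-enal | C=CCC[C@@H](O[Si](C)(C)C(C)(C)C)[C@H](C)C=O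
F8 | step 6 | (4R,5R,6E)-4-{[tert-butyl(dimethyl)silyl]oxy}-7-iodo-5,6-dimethylhept-6-enal | O=CCC[C@@H](O[Si](C)(C)C(C)(C)C)[C@H](C)/C(C)=C/I
A1 | alternative 1 | (S)-Wieland–Miescher ketone, (8aS)-8a-methyl-3,4,8,8a-tetrahydronaphthalene-1,6(2H,7H)-dione | C[C@]12CCC(=O)C=C1CCCC2=O
A2 | alternative 2 | 7-{[(2E,6E)-9-[(2S)-3,3-dimethyloxiran-2-yl]-3,7-dimethylnona-2,6-dien-1-yl]oxy}-6,8-dimethoxy-2H-chromen-2-one | COc1cc2ccc(=O)oc2c(OC)c1OC/C=C(C)/CC/C=C(C)/CC[C@@H]1OC1(C)C
A3 | alternative 3 | (4R,5R)-4-[(benzyloxy)methyl]-2,4,5-trimethylcyclohex-2-en-1-one | c1ccccc1COC[C@@]1(C)C=C(C)C(=O)C[C@H]1C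
A4 | alternative 3 | tert-butyl(dimethyl)[(3Z)-penta-1,3-dien-3-yloxy]silane | C/C=C(\O[Si](C)(C)C(C)(C)C)C=C
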